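## The problem

The target is a biflavonoid. A (2R)-5,7,3′,4′-tetrahydroxyflavanone carries, at C6′ of its ring B (ortho to the carbon bonded to C2), the C8 of a 5,7,3′,4′-tetrahydroxyflavone. The bond between the two halves is a biaryl bond with three ortho substituents (flavanone C2, the flavone C7 oxygen and the flavone ring oxygen at C8a). It therefore needs a coupling that tolerates crowding, and the flavanone must later be built on a hindered aldehyde carbon beside it.

C2 of the flavanone is the only stereocentre. Nothing in the molecule can relay to it, so a catalyst must set it. It lies on a benzylic C–O bond β to the C4 ketone and is erased by base through ring opening to the 2′-hydroxychalcone. It should therefore be made late and meet only neutral conditions afterwards.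

There are eight phenols, four of them in two catechols. The flavone pyranone is opened by hot hydroxide, and the flavone C2=C3 bond, the flavanone ketone and the benzylic C2–O bond can be over-reduced. One kind of protecting group, removable under neutral conditions, is needed.

The feature that makes the key step possible is the way the flavone pyranone (ring C) is fused to flavone ring A at C4a–C8a, with the oxygen-bearing C8a lying between C4a and the biaryl carbon C8. The bonds O1–C2, C3–C4 and C4–C4a then correspond to a phenol hydroxyl, a terminal alkyne and carbon monoxide on an aryl iodide. Ring C can be assembled in one operation from an ortho-iodophenol that already carries the biaryl bond, and the position of the iodine decides 8-aryl against 6-aryl.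

## Retrosynthesis

**21 from 20.** Only the eight O–benzyl bonds are cut. Benzyl is preferred to methyl, whose Lewis-acid cleavage endangers the flavanone, and to acetal-type ethers, which would fall off together with the dioxolane used earlier. Compound 20 has the full skeleton and the stereocentre. The forward step must cleave eight ethers without reducing the flavone C2=C3 bond, either C4 carbonyl or the benzylic C2–O bond.

**20 from 19.** The flavanone O1–C2 bond is cut, which leads to the 2′-hydroxychalcone 19. Two neighbouring cuts were weighed. Conjugate addition of a ring B boron reagent to a chromone would need transfer of an aryl group with a very large ortho substituent. Invertive closure of a β-hydroxy ketone would pass through a benzylic centre stabilised by the para benzyloxy group and risk erosion. The chosen cut removes the only stereocentre and leaves an achiral enone. The forward reaction must select one face of Cβ under kinetic control, because the closure is reversible.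

**19 from 14 and 17.** The Cα=Cβ bond is cut (Claisen–Schmidt condensation). This splits the molecule into flavone aldehyde 14 and the simple acetophenone 17, which comes from 15 through 16. The forward step must condense a hindered, electron-rich aldehyde while the flavone survives hydroxide at room temperature.

**14 from 13.** No skeletal bond is cut; the aldehyde is masked as a dioxolane. A free aldehyde ortho to the biaryl bond would close to a lactol with the ring A hydroxyl of 8 and 9, which is the hydroxyl the annulation needs. It would also not survive the organolithium used to make the boronate.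

**13 from 9, 10 and carbon monoxide (key cut).** O1–C2, C3–C4 and C4–C4a of the flavone are cut. Two neighbours were weighed:
- Suzuki–Miyaura coupling of an 8-iodoflavone with the ring B boronate needs a separate flavone synthesis, an 8- against 6-iodination and a coupling at a more crowded site.
- The route through a 3-aryl-2-hydroxyacetophenone and oxidative chalcone cyclisation needs strong base and oxidants that endanger the acetal and the ethers.

The chosen cut joins three pieces at once on a ring A that already carries the biaryl bond, and takes the flavone ring B from alkyne 10, one step from 1. The forward step must insert carbon monoxide faster than it couples directly, close 6-endo, and tolerate the substituents beside the iodide.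

**9 from 8.** The C–I bond is cut (electrophilic iodination ortho to the hydroxyl). Directed metalation would need a directing group and a strong base in the presence of four benzyl ethers and an acetal; it is held as the fallback. The forward step must attack C6 and not C4.

**8 from 7 and 5.** The biaryl bond is cut (Suzuki–Miyaura coupling). Ring A is the halide and ring B the boron partner, because 2,4,6-trioxygenated arylboron compounds lose boron easily. Both partners are small at this stage. The forward step must form a tri-ortho-substituted biaryl beside a free phenol.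

**Building blocks.** Compound 7 comes from 6 by iodination. Compound 5 comes from 1 through bromide 2, acetal 3 and aryllithium 4.

## Roads not taken

**Alternative 1:** The cut removes flavanone ring A at C8–C8a and C4a–C5. This leaves the (2R) sulfinyl dihydropyranone A2, which already carries ring B and the whole flavone, and the electron-rich diene A3.
- Forward step: A3 would add thermally across the C4a=C8a bond of A2. Loss of benzenesulfenic acid and methanol would aromatise the new ring to A1, the target with six benzyl ethers and a free 5,7-diol.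
- Merits: C2 could be set on the way to A2 by an asymmetric hetero-Diels–Alder reaction of aldehyde 14, which is irreversible. In this respect the road is better than the chosen one, whose oxa-Michael closure is reversible. Ring A also arrives unprotected.
- Weak points: A2 is a push–pull, tetrasubstituted dienophile that must be made by sulfenylation and oxidation next to the base-sensitive C2. Its cycloaddition needs heat and must be regioselective. A1 is the flavanone form most prone to ring opening, yet it would be released hot beside a sulfenic acid.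
- Comparison: the flavone, and so 14, must be built first in any case, which makes this road about three steps longer. Against the better stereo-defining step the chosen plan sets a purchased aromatic ring A, a two-step flavanone assembly from 14, and a stereocentre that afterwards meets only hydrogen on a neutral catalyst.

**Alternative 2:** The cut opens ring B at C1′–C2′ and C5′–C6′. The two carbons that join the halves become the alkyne of the (2R) propargylic ether A5, and C2′ to C5′ with both oxygens come from diene A6.
- Forward step: a cobalt-catalysed [4+2] addition of A6 to A5 would give the cyclohexa-1,4-diene A4, to be oxidised to the catechol ring.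
- Merits: no hindered biaryl coupling is needed, since the link is an alkyne made by sp–sp2 coupling. Here the road is better than the chosen one, which relies on a tri-ortho-substituted Suzuki–Miyaura coupling.
- Weak points: C2 must exist before ring B, as a propargylic ether carbon β to the ketone. It must survive amine base, a Lewis-acidic medium and the dehydrogenation of A4, and such conditions are known to turn flavanones into flavones or open them. The alkyne of A5 is flanked by a fully substituted flavone carbon. An enantioselective route to A5 is no smaller a problem than the one it replaces.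
- Comparison: the chosen plan does its demanding coupling early on small, robust partners and makes C2 in the penultimate step, so nothing oxidative or Lewis acidic follows it.

**Alternative 3:** The cut takes flavone ring A apart at C8–C8a, C6–C7 and C4a–C8a.
- Forward step: heating cyclobutenone A8 with the ring B siloxyalkyne A9 would give the resorcinol derivative A7 through a vinylketene.
- Merits: the biaryl bond and ring A arise together without cross-coupling. The mechanism dictates the regiochemistry, and the three oxygens emerge differentiated. This certainty is a real advantage over the chosen plan, whose two iodinations rest on a steric preference for the position beside the hydroxyl.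
- Weak points: neither A8 nor A9 is a catalogue compound, and A9 needs several steps of ynolate chemistry beside the acetal. The ethyl ether ends at flavone C5 and would need a Lewis-acid dealkylation, either after C2 exists or with extra protecting-group changes before. A7 still lacks the pyranone, so an ortho-iodination and the same carbonylative annulation would follow anyway.
- Comparison: this road replaces the three short steps that lead to 9 by a longer sequence. The chosen plan sets against it brevity, purchasable aromatic starting materials, one kind of protecting group and a directed-metalation fallback for the iodination.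

Key step: step 8

Remark: the bond between ring B C6′ and flavone C8 has no axial descriptor in the target, so it is treated as an axis that needs no control; compounds 1, 6 and 15 are taken as purchased.

## Route

Step 1
Reactants: 1 3,4-bis(benzyloxy)benzaldehyde
Product: 2 2-bromo-4,5-bis(benzyloxy)benzaldehyde
Conditions: Br2, NaOAc, AcOH, rt
Reagents that add atoms: bromine, BrBr
Why: Electrophilic aromatic bromination goes para to the 3-benzyloxy group (C6), as is usual for 3,4-dialkoxybenzaldehydes; NaOAc takes up HBr so that the benzyl ethers are not cleaved.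

Step 2
Reactants: 2 2-bromo-4,5-bis(benzyloxy)benzaldehyde
Product: 3 2-[2-bromo-4,5-bis(benzyloxy)phenyl]-1,3-dioxolane
Conditions: HOCH2CH2OH, TsOH·H2O (cat.), toluene, reflux, Dean–Stark
Reagents that add atoms: ethylene glycol, OCCO
Why: Acid-catalysed acetalisation with azeotropic removal of water; the dioxolane protects the aldehyde from the organolithium of step 3 and later prevents lactol formation with the ring A hydroxyl.

Step 3
Reactants: 3 2-[2-bromo-4,5-bis(benzyloxy)phenyl]-1,3-dioxolane
Product: 5 2-[4,5-bis(benzyloxy)-2-(1,3-dioxolan-2-yl)phenyl]-4,4,5,5-tetramethyl-1,3,2-dioxaborolane, via aryllithium 4 (not isolated)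
Conditions: n-BuLi, THF, −78 °C; then i-PrOBpin, −78 °C to rt
Reagents that add atoms: 2-isopropoxy-4,4,5,5-tetramethyl-1,3,2-dioxaborolane, CC(C)OB1OC(C)(C)C(C)(C)O1; n-butyllithium, [Li]CCCC (lithium held only in intermediate 4)
Why: Bromine–lithium exchange at −78 °C is faster than deprotonation of the benzyl ethers and gives 4, stabilised by the neighbouring dioxolane oxygen; borylation with the isopropoxy boronate gives the pinacol ester directly.

Step 4
Reactants: 6 3,5-bis(benzyloxy)phenol
Product: 7 2-iodo-3,5-bis(benzyloxy)phenol
Conditions: NIS (1.0 equiv), CH2Cl2, −20 to 0 °C, dark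
Reagents that add atoms: N-iodosuccinimide, O=C1CCC(=O)N1I
Why: Electrophilic iodination of a 3,5-dialkoxyphenol favours C2, flanked by the small hydroxyl and one ether, over C4, flanked by two ethers; one equivalent at low temperature limits di-iodination and the minor isomer is removed by chromatography.

Step 5
Reactants: 7 2-iodo-3,5-bis(benzyloxy)phenol; 5 2-[4,5-bis(benzyloxy)-2-(1,3-dioxolan-2-yl)phenyl]-4,4,5,5-tetramethyl-1,3,2-dioxaborolane
Product: 8 3,5-bis(benzyloxy)-2-[4,5-bis(benzyloxy)-2-(1,3-dioxolan-2-yl)phenyl]phenol
Conditions: Pd(OAc)2 (5 mol%), SPhos (10 mol%), K3PO4, toluene/H2O, 90 °C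
Reagents that add atoms: none
Why: Suzuki–Miyaura coupling; palladium with the dialkylbiarylphosphine SPhos couples electron-rich, doubly flanked aryl halides with ortho-substituted boronates, and the free phenol and the acetal tolerate aqueous phosphate.

Step 6
Reactants: 8 3,5-bis(benzyloxy)-2-[4,5-bis(benzyloxy)-2-(1,3-dioxolan-2-yl)phenyl]phenol
Product: 9 3,5-bis(benzyloxy)-2-[4,5-bis(benzyloxy)-2-(1,3-dioxolan-2-yl)phenyl]-6-iodophenol
Conditions: NIS (1.05 equiv), NaHCO3, CH2Cl2, 0 °C
Reagents that add atoms: N-iodosuccinimide, O=C1CCC(=O)N1I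
Why: Electrophilic ortho-iodination; C6 (between hydroxyl and ether) should be preferred to C4, which is shielded by two benzyloxy groups, one pushed towards C4 by the neighbouring aryl group. Ring B has only single alkoxy activation per free site and is inert to NIS without acid, and NaHCO3 keeps the acetal intact.

Step 7
Reactants: 1 3,4-bis(benzyloxy)benzaldehyde
Product: 10 1,2-bis(benzyloxy)-4-ethynylbenzene
Conditions: dimethyl (1-diazo-2-oxopropyl)phosphonate, K2CO3, MeOH/THF, rt
Reagents that add atoms: dimethyl (1-diazo-2-oxopropyl)phosphonate, CC(=O)C(=[N+]=[N-])P(=O)(OC)OC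
Why: Seyferth–Gilbert homologation in the Ohira–Bestmann form turns the aryl aldehyde into the terminal alkyne in one step under mild base that leaves the benzyl ethers untouched.

Step 8
Reactants: 9 3,5-bis(benzyloxy)-2-[4,5-bis(benzyloxy)-2-(1,3-dioxolan-2-yl)phenyl]-6-iodophenol; 10 1,2-bis(benzyloxy)-4-ethynylbenzene
Product: 13 5,7-bis(benzyloxy)-2-[3,4-bis(benzyloxy)phenyl]-8-[4,5-bis(benzyloxy)-2-(1,3-dioxolan-2-yl)phenyl]-4H-chromen-4-one, via ynone 11 (not isolated), via enaminone 12 (not isolated)
Conditions: PdCl2(PPh3)2 (5 mol%), CO (10 bar), Et2NH/toluene, 100 °C, no copper salt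
Reagents that add atoms: carbon monoxide, [C-]#[O+]; diethylamine, CCNCC (held only in intermediate 12)
Why: PdCl2(PPh3)2 is reduced in the flask to zerovalent palladium, which inserts into the C–I bond of 9, and CO insertion then gives an aroyl complex of divalent palladium. Amine-assisted transfer of the acetylide of 10 and reductive elimination give ynone 11, which creates C4–C4a and C3–C4. Diethylamine adds to the alkyne carbon β to the ketone to give enaminone 12; the neighbouring hydroxyl attacks the same carbon and expels the amine, which creates O1–C2 and closes the pyranone in a 6-endo mode (6-endo-trig on 12, equivalent to 6-endo-dig on 11). The closest known reaction type is the palladium-catalysed carbonylative annulation of ortho-iodophenols with terminal alkynes to flavones, established for 3,5-dialkoxy-2-iodophenols. No stereocentre is formed and the biaryl axis is not touched, because every new bond lies at least one atom away from it. Carbonylation must outrun direct alkynylation, which would end in a benzofuran; the copper-free medium, the CO pressure and the ready migration of an electron-rich aryl group to CO serve this. Closure must be 6-endo and not 5-exo (aurone), which the secondary amine secures through 12, and the crowded 2,6-disubstituted aroyl group disfavours capture by the amine as an amide. The 8-aryl constitution is fixed by the substrate, since its only hydroxyl lies between the iodide and the biaryl carbon.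

Step 9
Reactants: 13 5,7-bis(benzyloxy)-2-[3,4-bis(benzyloxy)phenyl]-8-[4,5-bis(benzyloxy)-2-(1,3-dioxolan-2-yl)phenyl]-4H-chromen-4-one
Product: 14 4,5-bis(benzyloxy)-2-{5,7-bis(benzyloxy)-2-[3,4-bis(benzyloxy)phenyl]-4-oxo-4H-chromen-8-yl}benzaldehyde
Conditions: 1 M HCl, THF, rt
Reagents that add atoms: water, O
Why: Acid-catalysed acetal hydrolysis; benzyl ethers and the γ-pyranone are stable to dilute aqueous acid at room temperature, and the hydroxyl that could have formed a lactol is now the ring oxygen.

Step 10
Reactants: 15 2,4,6-trihydroxyacetophenone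
Product: 17 2-hydroxy-4,6-bis(benzyloxy)acetophenone, via mono-benzyl ether 16 (not isolated)
Conditions: BnBr (2.1 equiv), K2CO3, DMF, rt
Reagents that add atoms: benzyl bromide, BrCc1ccccc1
Why: Williamson etherification; the 4-hydroxyl reacts first (16), then one ortho hydroxyl, and the last one stays hydrogen-bonded to the ketone and is not alkylated with two equivalents.

Step 11
Reactants: 14 4,5-bis(benzyloxy)-2-{5,7-bis(benzyloxy)-2-[3,4-bis(benzyloxy)phenyl]-4-oxo-4H-chromen-8-yl}benzaldehyde; 17 2-hydroxy-4,6-bis(benzyloxy)acetophenone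
Product: 19 (E)-1-[2-hydroxy-4,6-bis(benzyloxy)phenyl]-3-(4,5-bis(benzyloxy)-2-{5,7-bis(benzyloxy)-2-[3,4-bis(benzyloxy)phenyl]-4-oxo-4H-chromen-8-yl}phenyl)prop-2-en-1-one, via aldol adduct 18 (not isolated)
Conditions: KOH (50% aq.), EtOH/THF, rt
Reagents that add atoms: none
Why: Claisen–Schmidt condensation (aldol addition to 18, then elimination of water) gives the (E)-enone; as its phenoxide the chalcone does not cyclise, and the flavone withstands hydroxide at room temperature, where ring opening is slow.

Step 12
Reactants: 19 (E)-2′-hydroxychalcone from step 11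
Product: 20 (2R)-5,7-bis(benzyloxy)-2-(4,5-bis(benzyloxy)-2-{5,7-bis(benzyloxy)-2-[3,4-bis(benzyloxy)phenyl]-4-oxo-4H-chromen-8-yl}phenyl)chroman-4-one
Conditions: N-[3,5-bis(trifluoromethyl)phenyl]-N′-[(8α,9S)-6′-methoxycinchonan-9-yl]thiourea (20 mol%), toluene, 0 °C; stopped before equilibration, catalyst removed on silica
Reagents that add atoms: none
Why: Enantioselective intramolecular oxa-Michael addition (6-endo-trig) of a 2′-hydroxychalcone under bifunctional base and hydrogen-bond catalysis: the quinuclidine nitrogen activates the phenol, the thiourea binds the enone carbonyl, and the catalyst delivers oxygen to one face of Cβ, which sets C2 as (R). The quinine-derived catalyst is the one expected to give (2R); the quinidine-derived pseudo-enantiomer would be used if a model chalcone shows the opposite sense. The 6′-benzyloxy group twists the aryl ketone and favours closure, and unreacted 19 is recovered.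

Step 13
Reactants: 20 (2R)-octa-O-benzyl flavanone–flavone from step 12
Product: 21 (2R)-2-{2-[2-(3,4-dihydroxyphenyl)-5,7-dihydroxy-4-oxo-4H-chromen-8-yl]-4,5-dihydroxyphenyl}-5,7-dihydroxychroman-4-one
Conditions: H2 (1 atm), 10% Pd/C, THF/MeOH, rt
Reagents that add atoms: none
Why: Hydrogenolysis of the eight benzyl ethers is much faster than reduction of the flavone C2=C3 bond (a vinylogous ester) or of the chromanone ketone; the neutral medium gives no path for retro-oxa-Michael opening, so C2 keeps its configuration.

## Compound list

1 | 3,4-bis(benzyloxy)benzaldehyde | O=Cc1ccc(OCc2ccccc2)c(OCc2ccccc2)c1 | starting material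
2 | 2-bromo-4,5-bis(benzyloxy)benzaldehyde | O=Cc1cc(OCc2ccccc2)c(OCc2ccccc2)cc1Br | intermediate
3 | 2-[2-bromo-4,5-bis(benzyloxy)phenyl]-1,3-dioxolane | Brc1cc(OCc2ccccc2)c(OCc2ccccc2)cc1C1OCCO1 | intermediate
4 | [4,5-bis(benzyloxy)-2-(1,3-dioxolan-2-yl)phenyl]lithium | [Li]c1cc(OCc2ccccc2)c(OCc2ccccc2)cc1C1OCCO1 | intermediate
5 | 2-[4,5-bis(benzyloxy)-2-(1,3-dioxolan-2-yl)phenyl]-4,4,5,5-tetramethyl-1,3,2-dioxaborolane | CC1(C)OB(OC1(C)C)c1cc(OCc2ccccc2)c(OCc2ccccc2)cc1C1OCCO1 | intermediate
6 | 3,5-bis(benzyloxy)phenol | Oc1cc(OCc2ccccc2)cc(OCc2ccccc2)c1 | starting material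
7 | 2-iodo-3,5-bis(benzyloxy)phenol | Oc1cc(OCc2ccccc2)cc(OCc2ccccc2)c1I | intermediate
8 | 3,5-bis(benzyloxy)-2-[4,5-bis(benzyloxy)-2-(1,3-dioxolan-2-yl)phenyl]phenol | Oc1cc(OCc2ccccc2)cc(OCc2ccccc2)c1-c1cc(OCc2ccccc2)c(OCc2ccccc2)cc1C1OCCO1 | intermediate
9 | 3,5-bis(benzyloxy)-2-[4,5-bis(benzyloxy)-2-(1,3-dioxolan-2-yl)phenyl]-6-iodophenol | Oc1c(I)c(OCc2ccccc2)cc(OCc2ccccc2)c1-c1cc(OCc2ccccc2)c(OCc2ccccc2)cc1C1OCCO1 | intermediate
10 | 1,2-bis(benzyloxy)-4-ethynylbenzene | C#Cc1ccc(OCc2ccccc2)c(OCc2ccccc2)c1 | intermediate
11 | 1-{4,6-bis(benzyloxy)-3-[4,5-bis(benzyloxy)-2-(1,3-dioxolan-2-yl)phenyl]-2-hydroxyphenyl}-3-[3,4-bis(benzyloxy)phenyl]prop-2-yn-1-one | O=C(C#Cc1ccc(OCc2ccccc2)c(OCc2ccccc2)c1)c1c(O)c(-c2cc(OCc3ccccc3)c(OCc3ccccc3)cc2C2OCCO2)c(OCc2ccccc2)cc1OCc1ccccc1 | intermediate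
12 | 1-{4,6-bis(benzyloxy)-3-[4,5-bis(benzyloxy)-2-(1,3-dioxolan-2-yl)phenyl]-2-hydroxyphenyl}-3-[3,4-bis(benzyloxy)phenyl]-3-(diethylamino)prop-2-en-1-one (alkene geometry not fixed) | CCN(CC)C(=CC(=O)c1c(O)c(-c2cc(OCc3ccccc3)c(OCc3ccccc3)cc2C2OCCO2)c(OCc2ccccc2)cc1OCc1ccccc1)c1ccc(OCc2ccccc2)c(OCc2ccccc2)c1 | intermediate
13 | 5,7-bis(benzyloxy)-2-[3,4-bis(benzyloxy)phenyl]-8-[4,5-bis(benzyloxy)-2-(1,3-dioxolan-2-yl)phenyl]-4H-chromen-4-one | O=c1cc(-c2ccc(OCc3ccccc3)c(OCc3ccccc3)c2)oc2c(-c3cc(OCc4ccccc4)c(OCc4ccccc4)cc3C3OCCO3)c(OCc3ccccc3)cc(OCc3ccccc3)c12 | intermediate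
14 | 4,5-bis(benzyloxy)-2-{5,7-bis(benzyloxy)-2-[3,4-bis(benzyloxy)phenyl]-4-oxo-4H-chromen-8-yl}benzaldehyde | O=Cc1cc(OCc2ccccc2)c(OCc2ccccc2)cc1-c1c(OCc2ccccc2)cc(OCc2ccccc2)c2c(=O)cc(-c3ccc(OCc4ccccc4)c(OCc4ccccc4)c3)oc12 | intermediate
15 | 2,4,6-trihydroxyacetophenone | CC(=O)c1c(O)cc(O)cc1O | starting material
16 | 4-(benzyloxy)-2,6-dihydroxyacetophenone | CC(=O)c1c(O)cc(OCc2ccccc2)cc1O | intermediate
17 | 2-hydroxy-4,6-bis(benzyloxy)acetophenone | CC(=O)c1c(O)cc(OCc2ccccc2)cc1OCc1ccccc1 | intermediate
18 | 3-hydroxy-1-[2-hydroxy-4,6-bis(benzyloxy)phenyl]-3-(4,5-bis(benzyloxy)-2-{5,7-bis(benzyloxy)-2-[3,4-bis(benzyloxy)phenyl]-4-oxo-4H-chromen-8-yl}phenyl)propan-1-one (racemic) | O=C(CC(O)c1cc(OCc2ccccc2)c(OCc2ccccc2)cc1-c1c(OCc2ccccc2)cc(OCc2ccccc2)c2c(=O)cc(-c3ccc(OCc4ccccc4)c(OCc4ccccc4)c3)oc12)c1c(O)cc(OCc2ccccc2)cc1OCc1ccccc1 | intermediate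
19 | (E)-1-[2-hydroxy-4,6-bis(benzyloxy)phenyl]-3-(4,5-bis(benzyloxy)-2-{5,7-bis(benzyloxy)-2-[3,4-bis(benzyloxy)phenyl]-4-oxo-4H-chromen-8-yl}phenyl)prop-2-en-1-one | O=C(/C=C/c1cc(OCc2ccccc2)c(OCc2ccccc2)cc1-c1c(OCc2ccccc2)cc(OCc2ccccc2)c2c(=O)cc(-c3ccc(OCc4ccccc4)c(OCc4ccccc4)c3)oc12)c1c(O)cc(OCc2ccccc2)cc1OCc1ccccc1 | intermediate
20 | (2R)-5,7-bis(benzyloxy)-2-(4,5-bis(benzyloxy)-2-{5,7-bis(benzyloxy)-2-[3,4-bis(benzyloxy)phenyl]-4-oxo-4H-chromen-8-yl}phenyl)chroman-4-one | O=C1C[C@H](c2cc(OCc3ccccc3)c(OCc3ccccc3)cc2-c2c(OCc3ccccc3)cc(OCc3ccccc3)c3c(=O)cc(-c4ccc(OCc5ccccc5)c(OCc5ccccc5)c4)oc23)Oc2cc(OCc3ccccc3)cc(OCc3ccccc3)c21 | intermediate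
21 | (2R)-2-{2-[2-(3,4-dihydroxyphenyl)-5,7-dihydroxy-4-oxo-4H-chromen-8-yl]-4,5-dihydroxyphenyl}-5,7-dihydroxychroman-4-one | O=C1C[C@H](c2cc(O)c(O)cc2-c2c(O)cc(O)c3c(=O)cc(-c4ccc(O)c(O)c4)oc23)Oc2cc(O)cc(O)c21 | target

## Step count and least certain steps

Total: 13 steps. Longest linear sequence: 10 steps (steps 1, 2, 3, 5, 6, 8, 9, 11, 12, 13, from 1 to 21).

**Step 8 (key step).**
- Risk: oxidative addition to the very electron-rich, doubly flanked iodide may be slow because the free phenol is partly present as phenoxide. The aroyl palladium species may then be captured by diethylamine, or the aryl palladium species may couple with the alkyne before CO inserts.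
- Fallback: take the ring closure out of the palladium step. Setting out from 9, acetylation (Ac2O, pyridine) should give 3,5-bis(benzyloxy)-2-[4,5-bis(benzyloxy)-2-(1,3-dioxolan-2-yl)phenyl]-6-iodophenyl acetate F1. Carbonylative coupling of F1 with 10 under a tertiary amine that cannot add to the product (PdCl2(PPh3)2, Et3N, CO, THF) should give the isolable acetoxy ynone F2. Brief treatment of F2 with Et2NH in EtOH should remove the acetyl group as the amide and close the ring through 11 and 12, coming back to the route at 13.

**Step 12.**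
- Risk: poor facial selectivity, because the flavone substituent ortho to the enone crowds Cβ. Loss of enantiomeric purity through reversal of the closure, and incomplete conversion at equilibrium, are also possible.
- Fallback: separate ring closure from stereocontrol. Setting out from 19, NaOAc in EtOH/THF at reflux should give the racemic flavanone F3. Preparative chromatography on a polysaccharide-carbamate chiral stationary phase should give 20, where the route is rejoined. The (2S) enantiomer F4 would be returned to the equilibrium with 19 by base and recycled.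

**Step 6.**
- Risk: iodination at C4 (between the two ethers) or at both free positions, because both sites are activated by three oxygens and only sterics distinguish them.
- Fallback: directed ortho-metalation, which can reach only the position beside the directing group. Setting out from 8, NaH and diethylcarbamoyl chloride should give the O-aryl diethylcarbamate F5. Treatment with s-BuLi/TMEDA in THF at −78 °C and then I2 should give the iodo carbamate F6. KOH in EtOH at reflux should release the phenol and come back to the route at 9.

**Step 13.**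
- Risk: over-reduction (saturation of the flavone C2=C3 bond, hydrogenolytic opening of the benzylic C2–O bond of the flavanone, reduction of the C4 ketone), or stalling when partly deprotected material precipitates.
- Fallback: non-reductive debenzylation. Setting out from 20, BCl3 with pentamethylbenzene as benzyl cation scavenger in CH2Cl2 at −78 °C, then aqueous work-up, should lead directly to 21. This makes no new compound (F0).

## Further compounds

F1 | step 8 | 3,5-bis(benzyloxy)-2-[4,5-bis(benzyloxy)-2-(1,3-dioxolan-2-yl)phenyl]-6-iodophenyl acetate | CC(=O)Oc1c(I)c(OCc2ccccc2)cc(OCc2ccccc2)c1-c1cc(OCc2ccccc2)c(OCc2ccccc2)cc1C1OCCO1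
F2 | step 8 | 3,5-bis(benzyloxy)-2-[4,5-bis(benzyloxy)-2-(1,3-dioxolan-2-yl)phenyl]-6-{3-[3,4-bis(benzyloxy)phenyl]prop-2-ynoyl}phenyl acetate | CC(=O)Oc1c(C(=O)C#Cc2ccc(OCc3ccccc3)c(OCc3ccccc3)c2)c(OCc2ccccc2)cc(OCc2ccccc2)c1-c1cc(OCc2ccccc2)c(OCc2ccccc2)cc1C1OCCO1
F3 | step 12 | racemic 5,7-bis(benzyloxy)-2-(4,5-bis(benzyloxy)-2-{5,7-bis(benzyloxy)-2-[3,4-bis(benzyloxy)phenyl]-4-oxo-4H-chromen-8-yl}phenyl)chroman-4-one | O=C1CC(c2cc(OCc3ccccc3)c(OCc3ccccc3)cc2-c2c(OCc3ccccc3)cc(OCc3ccccc3)c3c(=O)cc(-c4ccc(OCc5ccccc5)c(OCc5ccccc5)c4)oc23)Oc2cc(OCc3ccccc3)cc(OCc3ccccc3)c21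
F4 | step 12 | (2S) enantiomer of 20 | O=C1C[C@@H](c2cc(OCc3ccccc3)c(OCc3ccccc3)cc2-c2c(OCc3ccccc3)cc(OCc3ccccc3)c3c(=O)cc(-c4ccc(OCc5ccccc5)c(OCc5ccccc5)c4)oc23)Oc2cc(OCc3ccccc3)cc(OCc3ccccc3)c21
F5 | step 6 | 3,5-bis(benzyloxy)-2-[4,5-bis(benzyloxy)-2-(1,3-dioxolan-2-yl)phenyl]phenyl N,N-diethylcarbamate | CCN(CC)C(=O)Oc1cc(OCc2ccccc2)cc(OCc2ccccc2)c1-c1cc(OCc2ccccc2)c(OCc2ccccc2)cc1C1OCCO1
F6 | step 6 | 3,5-bis(benzyloxy)-2-[4,5-bis(benzyloxy)-2-(1,3-dioxolan-2-yl)phenyl]-6-iodophenyl N,N-diethylcarbamate | CCN(CC)C(=O)Oc1c(I)c(OCc2ccccc2)cc(OCc2ccccc2)c1-c1cc(OCc2ccccc2)c(OCc2ccccc2)cc1C1OCCO1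
F0 | step 13 | none | none
A1 | alternative 1 | (2R)-flavanone–flavone with ring A of the flavanone as free 5,7-diol and six benzyl ethers | O=C1C[C@H](c2cc(OCc3ccccc3)c(OCc3ccccc3)cc2-c2c(OCc3ccccc3)cc(OCc3ccccc3)c3c(=O)cc(-c4ccc(OCc5ccccc5)c(OCc5ccccc5)c4)oc23)Oc2cc(O)cc(O)c21
A2 | alternative 1 | (2R)-2-(4,5-bis(benzyloxy)-2-{5,7-bis(benzyloxy)-2-[3,4-bis(benzyloxy)phenyl]-4-oxo-4H-chromen-8-yl}phenyl)-5-(phenylsulfinyl)-2,3-dihydro-4H-pyran-4-one | O=C1C[C@H](c2cc(OCc3ccccc3)c(OCc3ccccc3)cc2-c2c(OCc3ccccc3)cc(OCc3ccccc3)c3c(=O)cc(-c4ccc(OCc5ccccc5)c(OCc5ccccc5)c4)oc23)OC=C1S(=O)c1ccccc1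
A3 | alternative 1 | 1-methoxy-1,3-bis(trimethylsilyloxy)buta-1,3-diene | COC(O[Si](C)(C)C)=CC(=C)O[Si](C)(C)C
A4 | alternative 2 | (2R)-cycloadduct with ring B as a 1,2-bis(trimethylsilyloxy)cyclohexa-1,4-diene | O=C1C[C@H](C2=C(c3c(OCc4ccccc4)cc(OCc4ccccc4)c4c(=O)cc(-c5ccc(OCc6ccccc6)c(OCc6ccccc6)c5)oc34)CC(O[Si](C)(C)C)=C(O[Si](C)(C)C)C2)Oc2cc(OCc3ccccc3)cc(OCc3ccccc3)c21
A5 | alternative 2 | (2R)-5,7-bis(benzyloxy)-2-({5,7-bis(benzyloxy)-2-[3,4-bis(benzyloxy)phenyl]-4-oxo-4H-chromen-8-yl}ethynyl)chroman-4-one | O=C1C[C@H](C#Cc2c(OCc3ccccc3)cc(OCc3ccccc3)c3c(=O)cc(-c4ccc(OCc5ccccc5)c(OCc5ccccc5)c4)oc23)Oc2cc(OCc3ccccc3)cc(OCc3ccccc3)c21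
A6 | alternative 2 | 2,3-bis(trimethylsilyloxy)buta-1,3-diene | C=C(O[Si](C)(C)C)C(=C)O[Si](C)(C)C
A7 | alternative 3 | 2-[4,5-bis(benzyloxy)-2-(1,3-dioxolan-2-yl)phenyl]-5-ethoxy-3-(triisopropylsilyloxy)phenol | CCOc1cc(O)c(-c2cc(OCc3ccccc3)c(OCc3ccccc3)cc2C2OCCO2)c(O[Si](C(C)C)(C(C)C)C(C)C)c1
A8 | alternative 3 | 3-ethoxycyclobut-2-en-1-one | CCOC1=CC(=O)C1
A9 | alternative 3 | 2-{4,5-bis(benzyloxy)-2-[(triisopropylsilyloxy)ethynyl]phenyl}-1,3-dioxolane | CC(C)[Si](OC#Cc1cc(OCc2ccccc2)c(OCc2ccccc2)cc1C1OCCO1)(C(C)C)C(C)C
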